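**Plan**

- Retrosynthesis: remove the O-ethyl and O-methyl caps, open lactone B (O1–C2) to an (E)-o-hydroxycinnamate, then cut C8–C8a of benzene ring B back to a cyclobutenone.
- The cyclobutenone is cut at the carbinol C–C bond (1-ethoxyvinyllithium), at the ring–acrylate C–C bond (Stille) and at the ring C–OAr bond (isoscopoletin on squaric acid dichloride).
- Forward: the four-membered ring comes from squaric acid and coumarin A comes ready-made in isoscopoletin; benzene ring B then arises by ring expansion, the pyranone of unit B by lactonisation, and dealkylation ends the route.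
- Enabling feature: ring B of the 5-aryloxy-6,7-dihydroxycoumarin half has oxygens at C6 and C8a para to each other, C5–OAr and C7–O flanking C6, and the three-carbon chain on C4a. This is the substitution pattern of a hydroquinone formed from a 4-alkenyl-4-hydroxycyclobutenone.
- Stereochemistry: the target is achiral. The one stereocentre on the way (the cyclobutenone carbinol carbon) is racemic and is destroyed in the key step. The E-acrylate geometry comes from the stannane and is inverted by light for lactonisation.

Key step: step 6

Assumption: isoscopoletin is taken as purchasable; squaric acid dichloride is prepared fresh because it hydrolyses on storage.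

**Route**

Step 1
Reactants: 1 squaric acid (3,4-dihydroxycyclobut-3-ene-1,2-dione)
Product: 2 3,4-dichlorocyclobut-3-ene-1,2-dione (squaric acid dichloride)
Conditions: (COCl)2 (2.2 equiv), DMF (cat.), CH2Cl2, 0 to 40 °C; vacuum distillation
Reagents that add atoms: oxalyl chloride, O=C(Cl)C(Cl)=O
Why: The chloroiminium species formed from DMF and oxalyl chloride activates both vinylogous carboxylic acid hydroxyls, so the diacid should be converted into its bis(vinylogous acid chloride) as in ordinary acid chloride formation.

Step 2
Reactants: 2 3,4-dichlorocyclobut-3-ene-1,2-dione; 3 isoscopoletin (6-hydroxy-7-methoxy-2H-chromen-2-one)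
Product: 4 3-chloro-4-[(7-methoxy-2-oxo-2H-chromen-6-yl)oxy]cyclobut-3-ene-1,2-dione
Conditions: 3 and i-Pr2NEt (1.0 equiv each) added slowly to 2 (1.5 equiv), CH2Cl2/THF, −78 to 0 °C; anhydrous work-up
Reagents that add atoms: none
Why: Addition–elimination of the phenoxide at a chlorine-bearing ring carbon (vinylogous acyl substitution, an esterification of a vinylogous acid chloride) forms the hindered aryl–O–C bond without arene coupling, and the first aryloxy donor deactivates the remaining C–Cl so that substitution should stop at the mono stage while the dichloride is in excess.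

Step 3
Reactants: 5 methyl propiolate
Product: 6 methyl (E)-3-(tributylstannyl)acrylate
Conditions: Bu3SnH (1.05 equiv), AIBN (cat.), toluene, 80 °C; chromatography to separate the E isomer
Reagents that add atoms: tributyltin hydride, CCCC[SnH](CCCC)CCCC
Why: Radical-chain hydrostannation puts tin on the terminal alkyne carbon (β to the ester), and reversible stannyl radical addition equilibrates the alkene geometry so that the E isomer can be isolated from the Z and α isomers.

Step 4
Reactants: 4 3-chloro-4-[(7-methoxy-2-oxo-2H-chromen-6-yl)oxy]cyclobut-3-ene-1,2-dione; 6 methyl (E)-3-(tributylstannyl)acrylate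
Product: 7 methyl (E)-3-{2-[(7-methoxy-2-oxo-2H-chromen-6-yl)oxy]-3,4-dioxocyclobut-1-en-1-yl}acrylate
Conditions: Pd2(dba)3 (cat.), tri(2-furyl)phosphine, CuI (cat.), MeCN, 25 °C
Reagents that add atoms: none
Why: Stille cross-coupling: zerovalent palladium inserts readily into the C–Cl bond of the vinylogous acid chloride, CuI speeds transfer of the electron-poor alkenyl group from tin with retention of the E geometry, and the neutral medium should leave the aryl squarate and the coumarin lactone intact.

Step 5
Reactants: 7 methyl (E)-3-{2-[(7-methoxy-2-oxo-2H-chromen-6-yl)oxy]-3,4-dioxocyclobut-1-en-1-yl}acrylate; 8 ethyl vinyl ether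
Product: 10 racemic 4-(1-ethoxyvinyl)-4-hydroxy-3-[(7-methoxy-2-oxo-2H-chromen-6-yl)oxy]-2-[(E)-2-(methoxycarbonyl)vinyl]cyclobut-2-en-1-one, via 1-ethoxyvinyllithium 9 (not isolated)
Conditions: 8 (1.5 equiv), t-BuLi (1.05 equiv), THF, −78 to 0 °C; then added to 7, THF, −78 °C; aq. NH4Cl quench at −78 °C; filtration through Et3N-deactivated silica
Reagents that add atoms: none
Why: 1,2-Addition of an organolithium to a cyclobutenedione: the ring carbonyl next to the aryloxy-bearing carbon is the only ketone-like carbonyl (the other is a vinylogous ester deactivated by the aryloxy oxygen) and is electrophilic enough that, with one equivalent at −78 °C, it should outcompete the methyl ester and the coumarin lactone; the new carbinol carbon forms racemic, which is of no consequence.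

Step 6
Reactants: 10 racemic 4-(1-ethoxyvinyl)-4-hydroxy-3-[(7-methoxy-2-oxo-2H-chromen-6-yl)oxy]-2-[(E)-2-(methoxycarbonyl)vinyl]cyclobut-2-en-1-one
Product: 13 methyl (E)-3-{4-ethoxy-3,6-dihydroxy-2-[(7-methoxy-2-oxo-2H-chromen-6-yl)oxy]phenyl}acrylate, via dienylketene 11 (not isolated), via cyclohexadienone 12 (not isolated)
Conditions: degassed toluene (0.01 M), base-washed glassware, argon, 110 °C
Reagents that add atoms: none
Why: Heating should cause thermally allowed conrotatory four-electron opening of the C1–C4 bond of 10, in which the hydroxyl donor turns outward and so forces the 1-ethoxyvinyl group inward, giving the (Z)-dienylketene 11. A disrotatory six-electron electrocyclisation then joins the ketene carbon (future C8a) to the vinyl CH2 (future C8), closing ring B as cyclohexadienone 12, and enolisation gives hydroquinone 13 irreversibly. This is the Moore rearrangement of squarate-derived 4-alkenyl-4-hydroxycyclobutenones to hydroquinones. No stereocentre is created, and the racemic carbinol centre is consumed. The step needs the right substituent order and inward rotation of the vinyl group: the first is fixed in 10 by the regioselective carbonyl addition of step 5, the second by the outward preference of the hydroxyl, and the E-acrylate keeps its ester carbonyl out of reach of the ketene carbon. Acid-free, oxygen-free, dilute conditions protect the enol ether before ring opening, the hydroquinone after it, and the ketene from intermolecular trapping.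

Step 7
Reactants: 13 methyl (E)-3-{4-ethoxy-3,6-dihydroxy-2-[(7-methoxy-2-oxo-2H-chromen-6-yl)oxy]phenyl}acrylate
Product: 15 7-ethoxy-6-hydroxy-5-[(7-methoxy-2-oxo-2H-chromen-6-yl)oxy]-2H-chromen-2-one, via Z-cinnamate 14 (not isolated)
Conditions: hν (365 nm), degassed MeCN (dilute), 25 °C; then 50 °C to complete ring closure
Reagents that add atoms: none
Why: Photochemical E to Z isomerisation of an o-hydroxycinnamate followed by spontaneous lactonisation (intramolecular transesterification) of the Z isomer by its only ortho hydroxyl, the irreversible ring closure draining the photoequilibrium.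

Step 8
Reactants: 15 7-ethoxy-6-hydroxy-5-[(7-methoxy-2-oxo-2H-chromen-6-yl)oxy]-2H-chromen-2-one
Product: 16 6,7-dihydroxy-5-[(7-hydroxy-2-oxo-2H-chromen-6-yl)oxy]-2H-chromen-2-one (CNP0197949.0)
Conditions: BBr3 (8 equiv), CH2Cl2, −78 to 25 °C; then H2O
Reagents that add atoms: none
Why: Lewis acid ether cleavage: BBr3 binds the alkyl aryl ether oxygens and bromide removes the ethyl and methyl groups by SN2 attack, while the diaryl ether and the two lactones offer no alkyl carbon and should be returned unchanged on hydrolysis.

**Compound list**

1 | squaric acid | OC1=C(O)C(=O)C1=O | starting material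
2 | 3,4-dichlorocyclobut-3-ene-1,2-dione | ClC1=C(Cl)C(=O)C1=O | intermediate
3 | isoscopoletin (6-hydroxy-7-methoxy-2H-chromen-2-one) | COc1cc2oc(=O)ccc2cc1O | starting material
4 | 3-chloro-4-[(7-methoxy-2-oxo-2H-chromen-6-yl)oxy]cyclobut-3-ene-1,2-dione | COc1cc2oc(=O)ccc2cc1OC1=C(Cl)C(=O)C1=O | intermediate
5 | methyl propiolate | C#CC(=O)OC | starting material
6 | methyl (E)-3-(tributylstannyl)acrylate | CCCC[Sn](CCCC)(CCCC)/C=C/C(=O)OC | intermediate
7 | methyl (E)-3-{2-[(7-methoxy-2-oxo-2H-chromen-6-yl)oxy]-3,4-dioxocyclobut-1-en-1-yl}acrylate | COC(=O)/C=C/C1=C(Oc2cc3ccc(=O)oc3cc2OC)C(=O)C1=O | intermediate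
8 | ethyl vinyl ether | C=COCC | starting material
9 | 1-ethoxyvinyllithium | [Li]C(=C)OCC | intermediate
10 | racemic 4-(1-ethoxyvinyl)-4-hydroxy-3-[(7-methoxy-2-oxo-2H-chromen-6-yl)oxy]-2-[(E)-2-(methoxycarbonyl)vinyl]cyclobut-2-en-1-one | C=C(OCC)C1(O)C(=O)C(/C=C/C(=O)OC)=C1Oc1cc2ccc(=O)oc2cc1OC | intermediate
11 | dienylketene, methyl (2E,5Z)-7-ethoxy-6-hydroxy-5-[(7-methoxy-2-oxo-2H-chromen-6-yl)oxy]-4-(oxomethylidene)octa-2,5,7-trienoate | COC(=O)/C=C/C(=C=O)/C(Oc1cc2ccc(=O)oc2cc1OC)=C(/O)C(=C)OCC | intermediate
12 | cyclohexadienone, methyl (E)-3-{4-ethoxy-3-hydroxy-2-[(7-methoxy-2-oxo-2H-chromen-6-yl)oxy]-6-oxocyclohexa-1,3-dien-1-yl}acrylate | CCOC1=C(O)C(Oc2cc3ccc(=O)oc3cc2OC)=C(/C=C/C(=O)OC)C(=O)C1 | intermediate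
13 | methyl (E)-3-{4-ethoxy-3,6-dihydroxy-2-[(7-methoxy-2-oxo-2H-chromen-6-yl)oxy]phenyl}acrylate | CCOc1cc(O)c(/C=C/C(=O)OC)c(Oc2cc3ccc(=O)oc3cc2OC)c1O | intermediate
14 | methyl (Z)-3-{4-ethoxy-3,6-dihydroxy-2-[(7-methoxy-2-oxo-2H-chromen-6-yl)oxy]phenyl}acrylate | CCOc1cc(O)c(/C=C\C(=O)OC)c(Oc2cc3ccc(=O)oc3cc2OC)c1O | intermediate
15 | 7-ethoxy-6-hydroxy-5-[(7-methoxy-2-oxo-2H-chromen-6-yl)oxy]-2H-chromen-2-one | CCOc1cc2oc(=O)ccc2c(Oc2cc3ccc(=O)oc3cc2OC)c1O | intermediate
16 | 6,7-dihydroxy-5-[(7-hydroxy-2-oxo-2H-chromen-6-yl)oxy]-2H-chromen-2-one (CNP0197949.0) | O=c1ccc2cc(Oc3c(O)c(O)cc4oc(=O)ccc34)c(O)cc2o1 | target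

**Step count and risks**

Total steps: 8. Longest linear sequence: 7 steps (steps 1, 2, 4, 5, 6, 7, 8 from squaric acid); step 3 is a one-step side branch.

Steps most likely to fail:

1. Step 5. The hard organolithium may attack the coumarin lactone or the methyl ester, displace aryloxide by addition–elimination, or add to the vinylogous ester carbonyl, eroding chemo- and regioselectivity. The fallback replaces the nucleophile rather than the temperature. It sets out from 9, which is transmetalated with anhydrous CeCl3 in THF at −78 °C to (1-ethoxyvinyl)cerium dichloride F1. This weakly basic, oxophilic reagent is known to add to ketone carbonyls while sparing esters and lactones. Added to 7 at −78 °C and quenched with aq. NH4Cl, it should bring the route back at 10 without free organolithium ever meeting 7.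

2. Step 6. The electron-rich hydroquinone may be partly oxidised by adventitious air during thermolysis and isolation, giving inseparable hydroquinone/quinone mixtures. The fallback isolates ring B at the quinone oxidation level. It sets out from 10, which is thermolysed as before; the crude product is then stirred with Ag2O in ether to give the chromatographable methyl (E)-3-{4-ethoxy-2-[(7-methoxy-2-oxo-2H-chromen-6-yl)oxy]-3,6-dioxocyclohexa-1,4-dien-1-yl}acrylate F2. Reduction with aqueous Na2S2O4 in EtOAc just before the next step should return the route at 13.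

3. Step 7. Irradiation may cause competing [2+2] photodimerisation of the coumarin chromophores, photo-oxidation of the hydroquinone, or a stalled E/Z photoequilibrium. The fallback is a light-free nucleophilic catalysis that sets out from 13 and makes no new isolable compound (F0). With n-Bu3P (cat.) in degassed MeOH at 65 °C, reversible conjugate addition of the phosphine should free rotation about the former double bond, the ortho hydroxyl lactonises, and the phosphine is expelled. This should rejoin the route at 15.

**Further compounds**

F1 | step 5 | (1-ethoxyvinyl)cerium dichloride | C=C(OCC)[Ce](Cl)Cl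
F2 | step 6 | methyl (E)-3-{4-ethoxy-2-[(7-methoxy-2-oxo-2H-chromen-6-yl)oxy]-3,6-dioxocyclohexa-1,4-dien-1-yl}acrylate | CCOC1=CC(=O)C(/C=C/C(=O)OC)=C(Oc2cc3ccc(=O)oc3cc2OC)C1=O
F0 | step 7 | none | none
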